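**Retrosynthetic overview**
- Locants: tetralone half C1 (C=O), C2 (CH), C3 (CH2), C4 (C–OH), C4a, C8a, C8 (OH), its benzene ring being ring A; epoxyquinone half C1'/C4' (C=O), C2'/C3' (oxirane), C5' (OH); the halves are joined by C2–C2' and C4–C3'.
- Feature: without the oxirane, C2 is the γ-carbon of a 2-alkyl-1,4-naphthoquinone (C2–C2'=C3'–C4'=O) and, because C4 is quaternary, its only acidic sp3 centre; C1 is an aldehyde carbon on ring A, which C4 holds over one face of the cyclopentene.
- Target ⇒ (deprotection, C1 oxidation) ⇒ (C1-hydroxyl-directed epoxidation of C2'=C3') ⇒ bridged quinone carbinol ⇒ (C1–C2, intramolecular vinylogous aldol) ⇒ cyclopenta-fused quinone aldehyde.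
- Quinone aldehyde ⇒ (oxidative demethylation, silylation, hydride opening, asymmetric epoxidation) ⇒ aryl indene ⇒ (Negishi, C4–C4a) ⇒ enol triflate + protected 2-bromobenzaldehyde; enol triflate ⇒ (Parham acylation C4–C3'; amide alkylation C2–C3) ⇒ 3-bromoplumbagin.
- Ring order: naphthoquinone core (from plumbagin) → cyclopentene (step 6) → bridging six-membered ring (step 15) → oxirane (step 16).

Key step: step 15

Remark: the target SMILES is read as C2 R, C4 S, C2' R, C3' S in these locants, with the oxirane oxygen on the face of C2'–C3' that is syn to the C1–C8a–C4a bridge (endo); the Shi ketone is assumed to show on the aryl indene the facial sense it shows for 1-arylcycloalkenes.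

**Step 1**
Reactants: 1 plumbagin (5-hydroxy-2-methyl-1,4-naphthoquinone)
Product: 2 3-bromo-5-hydroxy-2-methyl-1,4-naphthoquinone
Conditions: Br2 (1.1 equiv), NaOAc, AcOH, rt
Reagents that add atoms: bromine, BrBr
Why: Addition of bromine to the only unsubstituted quinone carbon (C3') and acetate-promoted loss of HBr (addition–elimination bromination of a quinone) places the halogen that later becomes the C3' carbanion.

**Step 2**
Reactants: 2 3-bromo-5-hydroxy-2-methyl-1,4-naphthoquinone
Product: 3 3-bromo-5-(methoxymethoxy)-2-methyl-1,4-naphthoquinone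
Conditions: MOMCl, iPr2NEt, CH2Cl2, 0 °C to reflux
Reagents that add atoms: chloromethyl methyl ether, COCCl
Why: O-Alkylation of the peri phenol (MOM ether formation) with a hindered amine that does not add to the bromoquinone gives a group that survives base, organolithium and hydride and leaves with mild acid at the end.

**Step 3**
Reactants: 3 3-bromo-5-(methoxymethoxy)-2-methyl-1,4-naphthoquinone
Product: 5 3-bromo-1,4-dimethoxy-5-(methoxymethoxy)-2-methylnaphthalene, via hydroquinone 4 (not isolated)
Conditions: Na2S2O4, Bu4NBr, THF/H2O, rt; then aq. KOH, Me2SO4, rt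
Reagents that add atoms: dimethyl sulfate, COS(=O)(=O)OC
Why: Dithionite reduction and Williamson methylation in the same flask (reductive methylation) mask the quinone as its dimethyl ether, which tolerates the enolate, organolithium, palladium and hydride steps that follow.

**Step 4**
Reactants: 5 3-bromo-1,4-dimethoxy-5-(methoxymethoxy)-2-methylnaphthalene
Product: 6 3-bromo-2-(bromomethyl)-1,4-dimethoxy-5-(methoxymethoxy)naphthalene
Conditions: NBS (1.05 equiv), AIBN (5 mol%), PhCF3, 85 °C, visible light
Reagents that add atoms: N-bromosuccinimide, O=C1CCC(=O)N1Br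
Why: Wohl–Ziegler radical bromination should take the only benzylic C–H position, the methyl carbon that becomes C2, as it does for 2-bromo-3-methyl-1,4-dimethoxynaphthalenes, the non-polar radical conditions holding back bromination of the ring.

**Step 5**
Reactants: 6 3-bromo-2-(bromomethyl)-1,4-dimethoxy-5-(methoxymethoxy)naphthalene; 7 N,N-dimethylacetamide
Product: 9 3-[3-bromo-1,4-dimethoxy-5-(methoxymethoxy)naphthalen-2-yl]-N,N-dimethylpropanamide, via lithium enolate 8 (not isolated)
Conditions: 7, LDA, THF, −78 °C; then 6, −78 to 0 °C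
Reagents that add atoms: none
Why: SN2 alkylation of the amide enolate by the benzylic bromide (enolate alkylation) forms C2–C3 and brings in C3 and C4, the aryl bromide being inert to the enolate.

**Step 6**
Reactants: 9 3-[3-bromo-1,4-dimethoxy-5-(methoxymethoxy)naphthalen-2-yl]-N,N-dimethylpropanamide
Product: 11 4,9-dimethoxy-8-(methoxymethoxy)-2,3-dihydro-1H-cyclopenta[b]naphthalen-1-one (ketone at C4), via aryllithium 10 (not isolated)
Conditions: t-BuLi (2.1 equiv), THF, −78 to −20 °C; aq. NH4Cl
Reagents that add atoms: none
Why: Bromine–lithium exchange outruns attack on the amide, and the C3' aryllithium acylates itself 5-exo-trig on the dimethylamide (Parham cyclisation, forming C4–C3' and the five-membered ring), the amino alkoxide shielding the ketone until work-up.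

**Step 7**
Reactants: 11 4,9-dimethoxy-8-(methoxymethoxy)-2,3-dihydro-1H-cyclopenta[b]naphthalen-1-one
Product: 13 4,9-dimethoxy-8-(methoxymethoxy)-3H-cyclopenta[b]naphthalen-1-yl trifluoromethanesulfonate (C4–OTf, C3=C4), via potassium enolate 12 (not isolated)
Conditions: KHMDS, THF, −78 °C; then PhNTf2, −78 to 0 °C
Reagents that add atoms: N-phenylbis(trifluoromethanesulfonimide), O=S(=O)(N(c1ccccc1)S(=O)(=O)C(F)(F)F)C(F)(F)F
Why: The ketone can enolise only towards C3, and O-sulfonylation of that enolate (enol triflate formation) gives the coupling handle at C4.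

**Step 8**
Reactants: 14 2-bromo-6-hydroxybenzaldehyde
Product: 15 2-bromo-6-(methoxymethoxy)benzaldehyde
Conditions: MOMCl, iPr2NEt, CH2Cl2, 0 °C to rt
Reagents that add atoms: chloromethyl methyl ether, COCCl
Why: MOM ether formation on the salicylaldehyde-type phenol gives the same acid-labile phenol protection as on the quinone half.

**Step 9**
Reactants: 15 2-bromo-6-(methoxymethoxy)benzaldehyde
Product: 16 1-bromo-2-(dimethoxymethyl)-3-(methoxymethoxy)benzene
Conditions: HC(OMe)3 (5 equiv), PPTS (5 mol%), MeOH, rt; Et3N quench
Reagents that add atoms: trimethyl orthoformate, COC(OC)OC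
Why: Orthoformate-driven acetalisation under a weak acid that should leave the aryl MOM ether intact masks the aldehyde (C1) against the organometallic and hydride steps.

**Step 10**
Reactants: 16 1-bromo-2-(dimethoxymethyl)-3-(methoxymethoxy)benzene; 13 enol triflate
Product: 19 1-[2-(dimethoxymethyl)-3-(methoxymethoxy)phenyl]-4,9-dimethoxy-8-(methoxymethoxy)-3H-cyclopenta[b]naphthalene (aryl indene, C3=C4), via aryllithium 17 (not isolated), via arylzinc chloride 18 (not isolated)
Conditions: 16, n-BuLi, THF, −78 °C; ZnCl2 (1.1 equiv), −78 °C to rt; then 13, Pd2(dba)3 (2.5 mol%), SPhos (10 mol%), THF, 60 °C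
Reagents that add atoms: none
Why: Bromine–lithium exchange, transmetalation to zinc and palladium-catalysed Negishi coupling with the enol triflate form C4–C4a, the bulky biarylphosphine being chosen for the ortho-flanked junction and the acetal and MOM groups being inert to the arylzinc.

**Step 11**
Reactants: 19 aryl indene
Product: 20 (1S,2R)-1,2-epoxide of 19 in ring numbering (oxirane on C4 and C3; C4 S, C3 R)
Conditions: D-fructose-derived Shi ketone (30 mol%), KHSO5 (as Oxone), K2CO3, Bu4NHSO4, MeCN/CH2(OMe)2/aq. Na2B4O7–Na2EDTA buffer (pH 10.5), 0 °C; extractive work-up, crude used at once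
Reagents that add atoms: potassium peroxymonosulfate, [K+].[O-]S(=O)(=O)OO
Why: Shi asymmetric epoxidation through the chiral dioxirane and a spiro transition state is reliable for trisubstituted 1-arylcycloalkenes and should put oxygen on the face that makes C4 S, while the basic buffer spares the acid-labile benzylic epoxide, the acetal and the MOM ethers.

**Step 12**
Reactants: 20 epoxide
Product: 21 (S)-1-[2-(dimethoxymethyl)-3-(methoxymethoxy)phenyl]-4,9-dimethoxy-8-(methoxymethoxy)-2,3-dihydro-1H-cyclopenta[b]naphthalen-1-ol (tertiary C4 carbinol)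
Conditions: LiBEt3H (1 M in THF), THF, 0 °C to rt
Reagents that add atoms: none
Why: SN2 hydride opening at the secondary carbon C3 by a borohydride that is not Lewis acidic leaves the C4–O bond untouched, so C4 keeps the configuration set in step 11.

**Step 13**
Reactants: 21 tertiary carbinol
Product: 22 triethylsilyl ether of 21 (C4 S)
Conditions: TESOTf (1.3 equiv), 2,6-lutidine (3 equiv), CH2Cl2, −78 °C
Reagents that add atoms: triethylsilyl trifluoromethanesulfonate, CC[Si](CC)(CC)OS(=O)(=O)C(F)(F)F
Why: Silyl triflate silylation copes with the hindered tertiary alcohol and, at −78 °C with excess lutidine, should not activate the acetal or the MOM ethers; the ether keeps the C4 oxygen from closing a lactol on the aldehyde released next.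

**Step 14**
Reactants: 22 triethylsilyl ether
Product: 23 (S)-2-(methoxymethoxy)-6-[8-(methoxymethoxy)-4,9-dioxo-1-(triethylsilyloxy)-2,3,4,9-tetrahydro-1H-cyclopenta[b]naphthalen-1-yl]benzaldehyde (quinone aldehyde, C4 S)
Conditions: (NH4)2Ce(NO3)6 (2.5 equiv), MeCN/H2O (4:1), 0 °C, 15 min
Reagents that add atoms: water, O
Why: Oxidative demethylation of the 1,4-dimethoxynaphthalene by tetravalent cerium gives the quinone, and the acidic aqueous medium hydrolyses the dimethyl acetal in the same operation, while the aryl MOM ethers and the hindered tertiary silyl ether are expected to survive the short cold exposure.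

**Step 15**
Reactants: 23 quinone aldehyde
Product: 25 bridged quinone carbinol (C1–C2 bond closed; C1 S with the hydroxyl endo, that is syn to the C2'=C3' bridge; C2 R; C4 S), via lithium dienolate 24 (not isolated)
Conditions: DBU (0.5 equiv), LiCl (2 equiv), degassed MeCN (0.01 M), 0 °C, argon; AcOH quench
Reagents that add atoms: none
Why: Proposed new method: DBU, helped by Li+ chelated between the C4' carbonyl and the C5' OMOM group, removes a C2 proton (the only sp3 C–H conjugated to the quinone, since C4 is quaternary) to give the quinone-methide dienolate 24 (O–C4'=C3'–C2'=C2), whose C2 terminus adds to the aldehyde carbon C1 held above it by C4; the closest known reactions are vinylogous aldol additions of γ-enolisable enones and the base-induced quinone-methide tautomerism of 2-alkyl-1,4-naphthoquinones. The six-membered ring C1–C2–C3–C4–C4a–C8a closes 6-(enolexo)-exo-trig and turns the cyclopentene into a bicyclo[3.2.1]octene. C2 is set by the tether, because ring A hangs from C4 on one face of the five-membered ring and the new bond can form only cis to it. C1 should come out with the hydroxyl endo because the addition is reversible and only this epimer allows a lithium bridge or hydrogen bond from the C1 oxygen to the C1' carbonyl. The step needs site selectivity, secured by the quaternary C4 and the non-enolisable aldehyde, and it needs ring closure to outrun coupling of the dienolate and loss of silanol from C4, for which high dilution, exclusion of oxygen, low temperature and substoichiometric base are chosen; the product cannot be deprotonated again at C2, now a bridgehead.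

**Step 16**
Reactants: 25 bridged quinone carbinol
Product: 26 endo epoxide of 25 (oxirane on C2' and C3', oxygen syn to the C1–C8a–C4a bridge; C2' R, C3' R; other centres unchanged)
Conditions: Ti(OiPr)4 (1.2 equiv), t-BuOOH (anhydrous in decane, 3 equiv), 4 Å molecular sieves, CH2Cl2, −20 to 0 °C
Reagents that add atoms: tert-butyl hydroperoxide, CC(C)(C)OO
Why: In this hydroxyl-directed titanium alkoxide/hydroperoxide epoxidation of a hydroxy enone, the metal is held on the endo face by the C1 alkoxide and the C1' carbonyl and passes the peroxide oxygen to C2'–C3' by conjugate addition and ring closure, so both oxirane carbons receive oxygen on the face that unbound peroxide would avoid.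

**Step 17**
Reactants: 26 epoxy carbinol
Product: 27 C1 ketone (bis-MOM, triethylsilyl-protected target)
Conditions: Dess–Martin periodinane, NaHCO3, CH2Cl2, rt
Reagents that add atoms: none
Why: Dess–Martin oxidation converts the secondary benzylic alcohol into the aryl ketone under buffered neutral conditions; the bridgehead C2 cannot epimerise and the epoxide, silyl ether and MOM ethers are inert.

**Step 18**
Reactants: 27 protected target
Product: 28 CNP0220680.2 (target; C2 R, C4 S, C2' R, C3' S)
Conditions: TFA/H2O/CH2Cl2 (5:1:5), 0 °C to rt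
Reagents that add atoms: none
Why: Acidic hydrolysis removes the two carbonyl-chelated aryl MOM ethers and the tertiary silyl ether, while the fully substituted oxirane between two ketones and the bridgehead C4 carbinol resist ionisation, so no stereocentre is at risk.

**Compound list**
1 | plumbagin (5-hydroxy-2-methyl-1,4-naphthoquinone) | CC1=CC(=O)c2c(O)cccc2C1=O | starting material
2 | 3-bromo-5-hydroxy-2-methyl-1,4-naphthoquinone | CC1=C(Br)C(=O)c2c(O)cccc2C1=O | intermediate
3 | 3-bromo-5-(methoxymethoxy)-2-methyl-1,4-naphthoquinone | CC1=C(Br)C(=O)c2c(OCOC)cccc2C1=O | intermediate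
4 | 3-bromo-5-(methoxymethoxy)-2-methylnaphthalene-1,4-diol | Cc1c(Br)c(O)c2c(OCOC)cccc2c1O | intermediate (not isolated)
5 | 3-bromo-1,4-dimethoxy-5-(methoxymethoxy)-2-methylnaphthalene | COc1c(C)c(Br)c(OC)c2c(OCOC)cccc12 | intermediate
6 | 3-bromo-2-(bromomethyl)-1,4-dimethoxy-5-(methoxymethoxy)naphthalene | COc1c(CBr)c(Br)c(OC)c2c(OCOC)cccc12 | intermediate
7 | N,N-dimethylacetamide | CC(=O)N(C)C | starting material
8 | lithium enolate of N,N-dimethylacetamide | C=C(O[Li])N(C)C | intermediate (not isolated)
9 | 3-[3-bromo-1,4-dimethoxy-5-(methoxymethoxy)naphthalen-2-yl]-N,N-dimethylpropanamide | COc1c(CCC(=O)N(C)C)c(Br)c(OC)c2c(OCOC)cccc12 | intermediate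
10 | C3' aryllithium from 9 | COc1c(CCC(=O)N(C)C)c([Li])c(OC)c2c(OCOC)cccc12 | intermediate (not isolated)
11 | 4,9-dimethoxy-8-(methoxymethoxy)-2,3-dihydro-1H-cyclopenta[b]naphthalen-1-one | O=C1CCc2c1c(OC)c1c(OCOC)cccc1c2OC | intermediate
12 | potassium enolate of 11 | [K]OC1=CCc2c1c(OC)c1c(OCOC)cccc1c2OC | intermediate (not isolated)
13 | 4,9-dimethoxy-8-(methoxymethoxy)-3H-cyclopenta[b]naphthalen-1-yl trifluoromethanesulfonate | O=S(=O)(OC1=CCc2c1c(OC)c1c(OCOC)cccc1c2OC)C(F)(F)F | intermediate
14 | 2-bromo-6-hydroxybenzaldehyde | O=Cc1c(O)cccc1Br | starting material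
15 | 2-bromo-6-(methoxymethoxy)benzaldehyde | O=Cc1c(OCOC)cccc1Br | intermediate
16 | 1-bromo-2-(dimethoxymethyl)-3-(methoxymethoxy)benzene | COC(OC)c1c(OCOC)cccc1Br | intermediate
17 | [2-(dimethoxymethyl)-3-(methoxymethoxy)phenyl]lithium | COC(OC)c1c(OCOC)cccc1[Li] | intermediate (not isolated)
18 | [2-(dimethoxymethyl)-3-(methoxymethoxy)phenyl]zinc chloride | COC(OC)c1c(OCOC)cccc1[Zn]Cl | intermediate (not isolated)
19 | 1-[2-(dimethoxymethyl)-3-(methoxymethoxy)phenyl]-4,9-dimethoxy-8-(methoxymethoxy)-3H-cyclopenta[b]naphthalene | COC(OC)c1c(OCOC)cccc1C1=CCc2c1c(OC)c1c(OCOC)cccc1c2OC | intermediate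
20 | (1S,2R)-1,2-epoxide of 19 (C4 S, C3 R) | COC(OC)c1c(OCOC)cccc1[C@@]12O[C@@H]1Cc1c2c(OC)c2c(OCOC)cccc2c1OC | intermediate
21 | (S)-1-[2-(dimethoxymethyl)-3-(methoxymethoxy)phenyl]-4,9-dimethoxy-8-(methoxymethoxy)-2,3-dihydro-1H-cyclopenta[b]naphthalen-1-ol | COC(OC)c1c(OCOC)cccc1[C@@]1(O)CCc2c1c(OC)c1c(OCOC)cccc1c2OC | intermediate
22 | triethylsilyl ether of 21 (C4 S) | COC(OC)c1c(OCOC)cccc1[C@@]1(O[Si](CC)(CC)CC)CCc2c1c(OC)c1c(OCOC)cccc1c2OC | intermediate
23 | (S)-2-(methoxymethoxy)-6-[8-(methoxymethoxy)-4,9-dioxo-1-(triethylsilyloxy)-2,3,4,9-tetrahydro-1H-cyclopenta[b]naphthalen-1-yl]benzaldehyde | O=Cc1c(OCOC)cccc1[C@@]1(O[Si](CC)(CC)CC)CCC2=C1C(=O)c1c(OCOC)cccc1C2=O | intermediate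
24 | lithium quinone-methide dienolate of 23 (O–C4'=C3'–C2'=C2) | O=Cc1c(OCOC)cccc1[C@@]1(O[Si](CC)(CC)CC)CC=C2C1=C(O[Li])c1c(OCOC)cccc1C2=O | intermediate (not isolated)
25 | bridged quinone carbinol (C1 S, hydroxyl endo; C2 R; C4 S; bis-MOM; C4 triethylsilyl ether) | O[C@@H]1c2c(OCOC)cccc2[C@@]2(O[Si](CC)(CC)CC)C[C@@H]1C1=C2C(=O)c2c(OCOC)cccc2C1=O | intermediate
26 | endo 2',3'-epoxide of 25 (C2' R, C3' R; oxygen syn to the C1–C8a–C4a bridge) | O[C@@H]1c2c(OCOC)cccc2[C@@]2(O[Si](CC)(CC)CC)C[C@@H]1[C@@]13O[C@]12C(=O)c1c(OCOC)cccc1C3=O | intermediate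
27 | C1 ketone of 26 (bis-MOM, triethylsilyl-protected target) | O=C1c2c(OCOC)cccc2[C@@]2(O[Si](CC)(CC)CC)C[C@@H]1[C@@]13O[C@]12C(=O)c1c(OCOC)cccc1C3=O | intermediate
28 | CNP0220680.2 (C2 R, C4 S, C2' R, C3' S) | O=C1c2c(O)cccc2[C@@]2(O)C[C@@H]1[C@@]13O[C@]12C(=O)c1c(O)cccc1C3=O | target

**Step count**
Total: 18 steps. Longest linear sequence: 16 steps (steps 1–7 and 10–18, from plumbagin).

**Steps most likely to fail**

Step 15. The dienolate may not form with an amine base, or it may be diverted before it reaches the aldehyde, by coupling through its quinone-methide form, by electron transfer to unreacted quinone, or by vinylogous loss of triethylsilanol from C4. The C1 epimers may also fail to converge. The fallback uses known reactions, sets out from 22 and comes back to the route at 25; it makes the C1–C2 bond at the hydroquinone dimethyl ether level by a samarium Barbier cyclisation. Radical bromination of 22 at C2, its only benzylic C–H position (NBS, AIBN, K2CO3, PhCF3, 80 °C), would give the benzylic bromide F1. Hydrolysis of the acetal on wet silica with a trace of oxalic acid would give the bromo aldehyde F2. SmI2 in THF at −78 °C would convert the bromide into a benzylsamarium that adds to the aldehyde on the only face it can reach, giving the bridged carbinol F3 as C1 epimers. Dess–Martin oxidation to the bridged ketone F4 and NaBH4 reduction from the open exo face would give the endo carbinol F5. (NH4)2Ce(NO3)6 in MeCN/H2O would then release the quinone and give 25.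

Step 16. Oxygen transfer to the electron-poor, tetrasubstituted double bond may be too slow on the titanium template, or free hydroperoxide may attack from the exo face. The fallback sets out from 25 and comes back at 26; it gives up the Lewis-acid template for an anionic, alkoxide-anchored Weitz–Scheffer epoxidation. Compound 25 would be added to lithium tert-butyl peroxide (t-BuOOH, n-BuLi) in THF at −40 °C, so that the C1 lithium alkoxide holds the peroxide in a mixed aggregate and hands it to C2' from the endo face, the syn delivery known for hydroxy-substituted enones and vinyl sulfones. This makes no new compound (F0).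

Step 11. Facial discrimination may be poor on the crowded trisubstituted double bond, or the very electron-rich benzylic epoxide may rearrange before it is reduced. The fallback sets out from 11 and 16 and comes back at 21; it replaces asymmetric catalysis by resolution and bypasses steps 7 and 10 to 12. Aryllithium 17 (from 16 and n-BuLi), made less basic with anhydrous CeCl3, would be added to ketone 11 in THF at −78 °C to give the racemic tertiary carbinol F6. Its S enantiomer, which is 21, would be separated by preparative chromatography on a chiral stationary phase.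

**Further compounds**
F1 | step 15 | C2 bromide of 22 (C2 epimers) | COC(OC)c1c(OCOC)cccc1[C@@]1(O[Si](CC)(CC)CC)CC(Br)c2c1c(OC)c1c(OCOC)cccc1c2OC
F2 | step 15 | bromo aldehyde from F1 | O=Cc1c(OCOC)cccc1[C@@]1(O[Si](CC)(CC)CC)CC(Br)c2c1c(OC)c1c(OCOC)cccc1c2OC
F3 | step 15 | bridged carbinol with dimethoxynaphthalene (C1 epimers) | OC1c2c(OCOC)cccc2[C@@]2(O[Si](CC)(CC)CC)C[C@@H]1c1c2c(OC)c2c(OCOC)cccc2c1OC
F4 | step 15 | bridged C1 ketone with dimethoxynaphthalene | O=C1c2c(OCOC)cccc2[C@@]2(O[Si](CC)(CC)CC)C[C@@H]1c1c2c(OC)c2c(OCOC)cccc2c1OC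
F5 | step 15 | endo carbinol with dimethoxynaphthalene | O[C@@H]1c2c(OCOC)cccc2[C@@]2(O[Si](CC)(CC)CC)C[C@@H]1c1c2c(OC)c2c(OCOC)cccc2c1OC
F0 | step 16 | none | none
F6 | step 11 | racemic form of carbinol 21 | COC(OC)c1c(OCOC)cccc1C1(O)CCc2c1c(OC)c1c(OCOC)cccc1c2OC
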